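**Retrosynthetic overview**
1. The C3–H stereocentre lies between a ketone and an aryl ring and epimerises easily, so it is set late: the (3S) ketone comes from enantioselective protonation of the 4-silyloxy-2H-chromene (the enol silane of the isoflavanone), and only an acidic desilylation of the C7 phenol follows.
2. Ring C is disconnected at C2–C3 and C4–C4a: a cationic oxa-[4+2] annulation joins an aryloxymethyl chloride (ring A, O1 and C2, from resorcinol) to an aryl siloxyalkyne (C3, C4 and the whole chromene unit) and gives the enol silane directly.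
3. Enabling feature: ring C is an aryl alkyl ether with O1 between the C2 methylene and C8a of ring A. O1 stabilises a cation at C2 and, reinforced by the C7 oxygen para to C4a, makes C4a the nucleophilic arene carbon, while C3 (aryl-bearing) and C4 (carbonyl) carry the donor/acceptor pattern of an ynol ether.
4. Ring order: the pyran ring of the chromene unit first (3-methoxyphenol plus 3-methylbut-2-enal), ring A bought as resorcinol, ring C last in the key step.
5. Fragments: the siloxyalkyne by formylation, Ohira–Bestmann alkynylation and acetylide oxygenation/O-silylation; the chloromethyl ether by monosilylation, methylthiomethylation and S-chlorination.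

Key step: step 8

Assumption: the face to which the SnCl4/BINOL reagent delivers the proton is taken over from cyclic 2-aryl ketone enol silanes, which points to (S)-BINOL for the (3S) ketone; if the first run shows the opposite sense, (R)-BINOL is used and nothing else changes.

**Route**

Step 1
Reactants: 1 3-methoxyphenol; 2 3-methylbut-2-enal
Product: 3 chromene 7-methoxy-2,2-dimethyl-2H-chromene
Conditions: PhB(OH)2 (1 equiv), AcOH (cat.), toluene, reflux, Dean–Stark
Reagents that add atoms: none
Why: Phenylboronic acid-templated phenol–enal condensation (ortho-alkylation, dehydration and oxa-6π electrocyclisation), in which the C–C bond should form at the ring carbon ortho to OH and para to OMe, the more nucleophilic and less hindered site, so that the 7-methoxy chromene is expected as the main isomer.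

Step 2
Reactants: 3 7-methoxy-2,2-dimethyl-2H-chromene
Product: 5 aldehyde 7-methoxy-2,2-dimethyl-2H-chromene-6-carbaldehyde, via iminium chloride 4 (not isolated)
Conditions: POCl3, DMF, 0 → 50 °C; then ice-water
Reagents that add atoms: N,N-dimethylformamide, CN(C)C=O; water, O
Why: Vilsmeier–Haack formylation, for which C6 is para to the ring oxygen and ortho to the methoxy group and thus the most activated open arene position, while the gem-dimethyl group shields the C3=C4 alkene.

Step 3
Reactants: 5 7-methoxy-2,2-dimethyl-2H-chromene-6-carbaldehyde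
Product: 6 alkyne 6-ethynyl-7-methoxy-2,2-dimethyl-2H-chromene
Conditions: dimethyl (1-diazo-2-oxopropyl)phosphonate, K2CO3, MeOH, rt
Reagents that add atoms: dimethyl (1-diazo-2-oxopropyl)phosphonate, COP(=O)(OC)C(=[N+]=[N-])C(C)=O
Why: The Ohira–Bestmann modification of the Seyferth–Gilbert homologation turns the aldehyde into the terminal alkyne under mild carbonate conditions that should leave the chromene untouched.

Step 4
Reactants: 6 6-ethynyl-7-methoxy-2,2-dimethyl-2H-chromene
Product: 9 siloxyalkyne triisopropyl{[(7-methoxy-2,2-dimethyl-2H-chromen-6-yl)ethynyl]oxy}silane, via lithium acetylide 7 (not isolated), via lithium ynolate 8 (not isolated)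
Conditions: LiN(SiMe3)2 (2.1 equiv), t-BuOOH (1.0 equiv, anhydrous), THF, −78 → 0 °C; then i-Pr3SiOTf, −78 °C; filtration through Et3N-deactivated silica
Reagents that add atoms: tert-butyl hydroperoxide, CC(C)(C)OO; triisopropylsilyl trifluoromethanesulfonate, CC(C)[Si](C(C)C)(C(C)C)OS(=O)(=O)C(F)(F)F
Why: Oxygenation of a lithium acetylide with lithium tert-butyl peroxide (electrophilic O-transfer with loss of tert-butoxide) gives the ynolate, which the bulky silyl triflate should silylate on oxygen and not on carbon (ynolate O-silylation).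

Step 5
Reactants: 10 resorcinol
Product: 11 phenol 3-[(triisopropylsilyl)oxy]phenol
Conditions: i-Pr3SiCl (1.0 equiv), imidazole, resorcinol in excess (3 equiv), DMF, 0 °C → rt
Reagents that add atoms: triisopropylsilyl chloride, CC(C)[Si](Cl)(C(C)C)C(C)C
Why: Silyl ether formation, in which the excess of resorcinol and the bulk of the triisopropylsilyl group should hold the reaction at the monoether, the unreacted diol being washed out with water.

Step 6
Reactants: 11 3-[(triisopropylsilyl)oxy]phenol
Product: 13 thioacetal triisopropyl{3-[(methylsulfanyl)methoxy]phenoxy}silane, via sodium phenolate 12 (not isolated)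
Conditions: NaH, DMF, 0 °C; then MeSCH2Cl, 0 °C → rt
Reagents that add atoms: chloromethyl methyl sulfide, CSCCl
Why: Williamson etherification of the phenolate with the activated α-chloro sulfide, during which the hindered aryl silyl ether should not migrate at this temperature.

Step 7
Reactants: 13 triisopropyl{3-[(methylsulfanyl)methoxy]phenoxy}silane
Product: 14 chloromethyl ether [3-(chloromethoxy)phenoxy]triisopropylsilane
Conditions: SO2Cl2 (1.0 equiv), CH2Cl2, −78 → 0 °C; volatiles removed in vacuo, used crude
Reagents that add atoms: sulfuryl chloride, O=S(=O)(Cl)Cl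
Why: S-chlorination of the O,S-acetal and collapse of the chlorosulfonium ion (Pummerer-type fragmentation) is the standard conversion of methylthiomethyl ethers into chloromethyl ethers, and sulfur should react faster than the arene at low temperature.

Step 8
Reactants: 14 [3-(chloromethoxy)phenoxy]triisopropylsilane; 9 triisopropyl{[(7-methoxy-2,2-dimethyl-2H-chromen-6-yl)ethynyl]oxy}silane (1.2 equiv)
Product: 17 enol silane 3-(7-methoxy-2,2-dimethyl-2H-chromen-6-yl)-4,7-bis[(triisopropylsilyl)oxy]-2H-chromene, via aryloxymethyl cation 15 (not isolated), via silylketenium ion 16 (not isolated)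
Conditions: AgN(SO2CF3)2 (1.1 equiv), 2,6-di-tert-butyl-4-methylpyridine (1.5 equiv), 4 Å MS, CH2Cl2, −78 → −20 °C
Reagents that add atoms: none
Why: Proposed new method: AgN(SO2CF3)2 abstracts chloride from 14 to give the aryloxymethyl cation 15, the nucleophilic aryl-bearing carbon of siloxyalkyne 9 adds to it (C2–C3 bond) to give the silylketenium ion 16, and the ring A carbon ortho to the ether oxygen and para to the silyloxy group attacks the ketenium carbon (C4–C4a bond) before the hindered pyridine removes the arenium proton. The closest known reaction types are the cationic oxa-[4+2] annulation of aryl oxocarbenium ions with alkenes (oxa-Povarov reaction) and the acid-promoted Friedel–Crafts carbocyclisation of arene-tethered siloxyalkynes through silylketenium ions. Ring C closes in a six-membered Friedel–Crafts mode, formally 6-exo-dig at the ketenium carbon, with the C=O π bond that is broken outside the ring and the new C3=C4 enol bond inside it. No stereocentre is created, because C3 emerges sp2 in the enol silane and is left for step 9. The step needs chemoselectivity for the ynol ether over the chromene alkene and both arenes, which the much higher π-nucleophilicity of the siloxyalkyne should secure, and regioselectivity for C4a over C8, which the para-directing silyloxy group and its bulk next to C8 should secure. The pyridine base keeps the medium free of acid, so that the enol silane and the chromene should survive.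

Step 9
Reactants: 17 3-(7-methoxy-2,2-dimethyl-2H-chromen-6-yl)-4,7-bis[(triisopropylsilyl)oxy]-2H-chromene
Product: 18 ketone (3S)-3-(7-methoxy-2,2-dimethyl-2H-chromen-6-yl)-7-[(triisopropylsilyl)oxy]-2,3-dihydro-4H-chromen-4-one
Conditions: SnCl4 (1.1 equiv), (S)-BINOL (1.2 equiv), toluene, −78 °C; then aq. NaHCO3 at −78 °C
Reagents that add atoms: none
Why: Enantioselective protonation of a silyl enol ether by a Lewis acid-assisted chiral Brønsted acid, in which the tin-bound binaphthol transfers its activated proton to one enantiotopic face of C3 of this cyclic 2-aryl enol silane, the substrate class the reagent serves best, (S)-BINOL being chosen to give the (3S) ketone.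

Step 10
Reactants: 18 (3S)-3-(7-methoxy-2,2-dimethyl-2H-chromen-6-yl)-7-[(triisopropylsilyl)oxy]-2,3-dihydro-4H-chromen-4-one
Product: 19 target (3S)-7-hydroxy-3-(7-methoxy-2,2-dimethyl-2H-chromen-6-yl)-2,3-dihydro-4H-chromen-4-one
Conditions: HF·pyridine, pyridine, THF, 0 °C → rt
Reagents that add atoms: none
Why: Fluoride-driven cleavage of the aryl silyl ether in the acidic HF/pyridine buffer, where no base is present, so that the C3 stereocentre should not enolise and the chromene should survive.

**Compound list**
1 | 3-methoxyphenol | COc1cccc(O)c1 | starting material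
2 | 3-methylbut-2-enal | CC(C)=CC=O | starting material
3 | 7-methoxy-2,2-dimethyl-2H-chromene | COc1ccc2C=CC(C)(C)Oc2c1 | intermediate
4 | N-[(7-methoxy-2,2-dimethyl-2H-chromen-6-yl)methylidene]-N-methylmethanaminium chloride (iminium chloride) | COc1cc2OC(C)(C)C=Cc2cc1C=[N+](C)C.[Cl-] | intermediate
5 | 7-methoxy-2,2-dimethyl-2H-chromene-6-carbaldehyde | COc1cc2OC(C)(C)C=Cc2cc1C=O | intermediate
6 | 6-ethynyl-7-methoxy-2,2-dimethyl-2H-chromene | COc1cc2OC(C)(C)C=Cc2cc1C#C | intermediate
7 | lithium (7-methoxy-2,2-dimethyl-2H-chromen-6-yl)acetylide | COc1cc2OC(C)(C)C=Cc2cc1C#[C-].[Li+] | intermediate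
8 | lithium 2-(7-methoxy-2,2-dimethyl-2H-chromen-6-yl)ethyn-1-olate (lithium ynolate) | COc1cc2OC(C)(C)C=Cc2cc1C#C[O-].[Li+] | intermediate
9 | triisopropyl{[(7-methoxy-2,2-dimethyl-2H-chromen-6-yl)ethynyl]oxy}silane | COc1cc2OC(C)(C)C=Cc2cc1C#CO[Si](C(C)C)(C(C)C)C(C)C | intermediate
10 | resorcinol | Oc1cccc(O)c1 | starting material
11 | 3-[(triisopropylsilyl)oxy]phenol | Oc1cccc(O[Si](C(C)C)(C(C)C)C(C)C)c1 | intermediate
12 | sodium 3-[(triisopropylsilyl)oxy]phenolate | [Na+].[O-]c1cccc(O[Si](C(C)C)(C(C)C)C(C)C)c1 | intermediate
13 | triisopropyl{3-[(methylsulfanyl)methoxy]phenoxy}silane | CSCOc1cccc(O[Si](C(C)C)(C(C)C)C(C)C)c1 | intermediate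
14 | [3-(chloromethoxy)phenoxy]triisopropylsilane | ClCOc1cccc(O[Si](C(C)C)(C(C)C)C(C)C)c1 | intermediate
15 | {3-[(triisopropylsilyl)oxy]phenoxy}methylium bis(trifluoromethanesulfonyl)imide (aryloxymethyl cation) | C=[O+]c1cccc(O[Si](C(C)C)(C(C)C)C(C)C)c1.FC(F)(F)S(=O)(=O)[N-]S(=O)(=O)C(F)(F)F | intermediate
16 | [2-(7-methoxy-2,2-dimethyl-2H-chromen-6-yl)-3-{3-[(triisopropylsilyl)oxy]phenoxy}prop-1-en-1-ylidene](triisopropylsilyl)oxonium bis(trifluoromethanesulfonyl)imide (silylketenium ion) | COc1cc2OC(C)(C)C=Cc2cc1C(COc1cccc(O[Si](C(C)C)(C(C)C)C(C)C)c1)=C=[O+][Si](C(C)C)(C(C)C)C(C)C.FC(F)(F)S(=O)(=O)[N-]S(=O)(=O)C(F)(F)F | intermediate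
17 | 3-(7-methoxy-2,2-dimethyl-2H-chromen-6-yl)-4,7-bis[(triisopropylsilyl)oxy]-2H-chromene | COc1cc2OC(C)(C)C=Cc2cc1C1=C(O[Si](C(C)C)(C(C)C)C(C)C)c2ccc(O[Si](C(C)C)(C(C)C)C(C)C)cc2OC1 | intermediate
18 | (3S)-3-(7-methoxy-2,2-dimethyl-2H-chromen-6-yl)-7-[(triisopropylsilyl)oxy]-2,3-dihydro-4H-chromen-4-one | COc1cc2c(cc1[C@H]1COc3cc(O[Si](C(C)C)(C(C)C)C(C)C)ccc3C1=O)C=CC(C)(C)O2 | intermediate
19 | (3S)-7-hydroxy-3-(7-methoxy-2,2-dimethyl-2H-chromen-6-yl)-2,3-dihydro-4H-chromen-4-one | COc1cc2c(cc1[C@H]1COc3cc(O)ccc3C1=O)C=CC(C)(C)O2 | target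

**Step count and risks**

Total step count: 10. Longest linear sequence: 7 steps (steps 1, 2, 3, 4, 8, 9, 10).

Steps most likely to fail:

Step 8 (carries the label for a proposed new method). The aryloxymethyl cation may alkylate ring A of a second molecule, or the silylketenium ion may lose its silyl group or add a second alkyne before the ring closes. The fallback builds the two bonds one after the other by known chemistry; it sets out from the lithium ynolate 8 and the chloromethyl ether 14 and comes back to the route at 17. Ynolate 8 is quenched with dilute aqueous HCl to give (7-methoxy-2,2-dimethyl-2H-chromen-6-yl)acetic acid F1. F1 is treated with LiN(i-Pr)2 (2.1 equiv, THF, −78 °C) and C-alkylated with 14 to give racemic 2-(7-methoxy-2,2-dimethyl-2H-chromen-6-yl)-3-{3-[(triisopropylsilyl)oxy]phenoxy}propanoic acid F2, which forms the C2–C3 bond. Intramolecular Friedel–Crafts acylation (trifluoroacetic anhydride, CH2Cl2, 0 °C) para to the silyloxy group should then close ring C and give racemic 3-(7-methoxy-2,2-dimethyl-2H-chromen-6-yl)-7-[(triisopropylsilyl)oxy]-2,3-dihydro-4H-chromen-4-one F3. Enol silylation of F3 (i-Pr3SiOTf, Et3N, CH2Cl2, 0 °C), possible only towards C3, returns to 17.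

Step 9. Facial selectivity of the proton transfer to the hindered triisopropylsilyl enol ether may be poor, or non-selective background hydrolysis and acid damage to the chromene may compete. The fallback replaces protonation by reduction under dynamic kinetic resolution; it sets out from 17 and comes back at 18. Mild hydrolysis of the enol silane (dilute aq. HCl, THF, 0 °C; the aryl silyl ether should stay) gives the racemic ketone F3. Asymmetric transfer hydrogenation (RuCl[(S,S)-TsDPEN](p-cymene), HCO2H/Et3N, EtOAc, 40 °C), in which C3 racemises faster than the ketone is reduced, should give cis-(3S,4S)-3-(7-methoxy-2,2-dimethyl-2H-chromen-6-yl)-7-[(triisopropylsilyl)oxy]-3,4-dihydro-2H-chromen-4-ol F4; the configuration follows the usual sense of this catalyst with aryl ketones. Oxidation of F4 with Dess–Martin periodinane (NaHCO3, CH2Cl2, 0 °C) returns to 18 without touching C3.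

Step 7. SO2Cl2 or the sulfenyl chloride it releases may chlorinate or sulfenylate the electron-rich ring A, and the chloromethyl ether may hydrolyse on handling. The fallback avoids any chlorinating agent; it sets out from phenol 11 and comes back at 17. O-Alkylation of 11 with bromomethyl acetate (K2CO3, acetone, rt) gives the bench-stable {3-[(triisopropylsilyl)oxy]phenoxy}methyl acetate F5. F5 is ionised in the presence of siloxyalkyne 9 with Me3SiN(SO2CF3)2 and 2,6-di-tert-butyl-4-methylpyridine (CH2Cl2, −78 °C) to the same cation 15, which continues through 16 to 17.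

Further compounds
F1 | step 8 | (7-methoxy-2,2-dimethyl-2H-chromen-6-yl)acetic acid | COc1cc2OC(C)(C)C=Cc2cc1CC(=O)O
F2 | step 8 | racemic 2-(7-methoxy-2,2-dimethyl-2H-chromen-6-yl)-3-{3-[(triisopropylsilyl)oxy]phenoxy}propanoic acid | COc1cc2OC(C)(C)C=Cc2cc1C(COc1cccc(O[Si](C(C)C)(C(C)C)C(C)C)c1)C(=O)O
F3 | step 8 | racemic 3-(7-methoxy-2,2-dimethyl-2H-chromen-6-yl)-7-[(triisopropylsilyl)oxy]-2,3-dihydro-4H-chromen-4-one | COc1cc2c(cc1C1COc3cc(O[Si](C(C)C)(C(C)C)C(C)C)ccc3C1=O)C=CC(C)(C)O2
F4 | step 9 | (3S,4S)-3-(7-methoxy-2,2-dimethyl-2H-chromen-6-yl)-7-[(triisopropylsilyl)oxy]-3,4-dihydro-2H-chromen-4-ol | COc1cc2c(cc1[C@H]1COc3cc(O[Si](C(C)C)(C(C)C)C(C)C)ccc3[C@H]1O)C=CC(C)(C)O2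
F5 | step 7 | {3-[(triisopropylsilyl)oxy]phenoxy}methyl acetate | CC(=O)OCOc1cccc(O[Si](C(C)C)(C(C)C)C(C)C)c1
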